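The target is a diaryl ether pentaol carrying two sulfate esters, so the only strategic disconnection is at the two O–S bonds: O–C3 of ring A (the 3,5-dioxygenated phenoxy ring) and O–C4' of ring B (the 2,4,6-trioxygenated ring, ether at C1'). One biocatalytic operation, sulfuryl transfer from 4-nitrophenyl sulfate by a bacterial aryl sulfotransferase, should install both on unprotected 2-(3,5-dihydroxyphenoxy)benzene-1,3,5-triol. It exploits the equivalence of the C3 and C5 hydroxyls of ring A and the exposed C4' hydroxyl of ring B, para to the ether, against the flanked C2'/C6' hydroxyls. The pentaol is reached in three robust steps: Dakin-type oxidation, Ullmann etherification, global demethylation.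

Key step: step 4

Remark: the target is drawn as the free bis(hydrogen sulfate); aryl hydrogen sulfates are kept as salts, so 10 would be isolated as its dipotassium salt (the potassium of the donor stays as counter-ion), the drawn acid being its neutral form.

Step 1
Reactants: 1 2,4,6-trimethoxybenzaldehyde
Product: 3 2,4,6-trimethoxyphenol, via 2,4,6-trimethoxyphenyl formate 2 (not isolated)
Conditions: mCPBA (1.3 equiv), CH2Cl2, 0 °C to rt; aq. Na2S2O3/NaHCO3 wash; then K2CO3 (0.1 equiv), MeOH, rt, Ar
Reagents that add atoms: mCPBA (3-chloroperoxybenzoic acid), O=C(OO)c1cccc(Cl)c1
Why: Baeyer–Villiger oxidation of an electron-rich aryl aldehyde (the peracid variant of the Dakin oxidation): the 2,4,6-trimethoxyphenyl group migrates to oxygen far faster than hydride, giving formate 2, whose base-catalysed methanolysis frees phenol 3 under conditions that touch none of the methyl ethers.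

Step 2
Reactants: 3 2,4,6-trimethoxyphenol; 4 1-bromo-3,5-dimethoxybenzene
Product: 5 2-(3,5-dimethoxyphenoxy)-1,3,5-trimethoxybenzene
Conditions: CuI (10 mol%), picolinic acid (20 mol%), K3PO4 (2 equiv), DMSO, 90 °C, Ar
Reagents that add atoms: none
Why: Ullmann-type C–O coupling: picolinate-ligated monovalent copper is a catalyst system known to arylate 2,6-disubstituted phenoxides with aryl bromides, bromide 4 has no ortho substituent to add further hindrance, and exclusion of air protects the electron-rich phenoxide of 3 from oxidation.

Step 3
Reactants: 5 2-(3,5-dimethoxyphenoxy)-1,3,5-trimethoxybenzene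
Product: 6 2-(3,5-dihydroxyphenoxy)benzene-1,3,5-triol
Conditions: BBr3 (8 equiv), CH2Cl2, −78 °C to rt, Ar; then ice-water, EtOAc extraction under Ar; used at once
Reagents that add atoms: none
Why: Lewis-acid cleavage of aryl methyl ethers: BBr3 complexes each methoxy oxygen and bromide removes the methyl group by SN2 attack, while the diaryl ether C–O bonds, which offer no sp3 carbon for attack, stay intact, so aqueous work-up should release all five phenols.

Step 4
Reactants: 6 2-(3,5-dihydroxyphenoxy)benzene-1,3,5-triol; 7 potassium 4-nitrophenyl sulfate
Product: 10 3-hydroxy-5-(2,6-dihydroxy-4-sulfooxyphenoxy)phenyl hydrogen sulfate (target), via ring B 4'-O-monosulfate 8 (not isolated), via ring A 3-O-monosulfate 9 (not isolated)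
Conditions: aryl sulfotransferase from Desulfitobacterium hafniense (recombinant), 7 (2.2–2.5 equiv, in portions), degassed Tris–glycine buffer pH 8.5–8.9, DMSO (5% v/v), 30 °C, Ar; adjust to pH 7.5, EtOAc wash; Sephadex LH-20 then C18 (water/MeOH); K+ form
Reagents that add atoms: potassium 4-nitrophenyl sulfate (7), O=[N+]([O-])c1ccc(OS(=O)(=O)[O-])cc1.[K+]
Why: The enzyme runs a ping-pong sequence in which the sulfuryl group of 7 is first passed to an active-site nucleophile (a histidine in the structurally characterised members of this enzyme family) with release of 4-nitrophenolate, and is then handed to a phenolate oxygen of the bound acceptor, so 6 is sulfated once to 8 or 9 and a second cycle converts either monosulfate into 10; the low pKa of 4-nitrophenol makes each transfer downhill. The closest known reaction type is the PAPS-independent bacterial aryl sulfotransferase sulfation of flavonoids, stilbenes and phenolic acids with 4-nitrophenyl sulfate, applied here to a phlorotannin-type pentaol. No ring is closed and no stereocentre is created; the step forms only the O–S bonds at O–C3 of ring A and O–C4' of ring B. The selectivity needed is one sulfate per ring and, on ring B, O–C4' in preference to O–C2'/O–C6'. The C3 and C5 hydroxyls of ring A are equivalent, so a first transfer to this ring can only give the correct pattern and the resulting sulfate anion makes that ring a poorer acceptor than the still neutral one, while on ring B the C4' hydroxyl is para to the ether and unhindered and the C2'/C6' hydroxyls are crowded by the aryloxy group at C1'. Dosing 7 near two equivalents and stopping by HPLC at the maximum of the disulfate peak should limit trisulfation, and 10 should be the only disulfate with a symmetric ring B and an unsymmetric ring A, which should make its NMR assignment straightforward.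

Compound list
1 | 2,4,6-trimethoxybenzaldehyde | COc1cc(OC)c(C=O)c(OC)c1 | starting material
2 | 2,4,6-trimethoxyphenyl formate | COc1cc(OC)c(OC=O)c(OC)c1 | intermediate
3 | 2,4,6-trimethoxyphenol | COc1cc(OC)c(O)c(OC)c1 | intermediate
4 | 1-bromo-3,5-dimethoxybenzene | COc1cc(Br)cc(OC)c1 | starting material
5 | 2-(3,5-dimethoxyphenoxy)-1,3,5-trimethoxybenzene | COc1cc(OC)cc(Oc2c(OC)cc(OC)cc2OC)c1 | intermediate
6 | 2-(3,5-dihydroxyphenoxy)benzene-1,3,5-triol | Oc1cc(O)cc(Oc2c(O)cc(O)cc2O)c1 | intermediate
7 | potassium 4-nitrophenyl sulfate | O=[N+]([O-])c1ccc(OS(=O)(=O)[O-])cc1.[K+] | starting material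
8 | 4-(3,5-dihydroxyphenoxy)-3,5-dihydroxyphenyl hydrogen sulfate (ring B 4'-O-monosulfate) | Oc1cc(O)cc(Oc2c(O)cc(OS(=O)(=O)O)cc2O)c1 | intermediate
9 | 3-hydroxy-5-(2,4,6-trihydroxyphenoxy)phenyl hydrogen sulfate (ring A 3-O-monosulfate) | O=S(=O)(O)Oc1cc(O)cc(Oc2c(O)cc(O)cc2O)c1 | intermediate
10 | 3-hydroxy-5-(2,6-dihydroxy-4-sulfooxyphenoxy)phenyl hydrogen sulfate | O=S(=O)(O)Oc1cc(O)cc(Oc2c(O)cc(OS(=O)(=O)O)cc2O)c1 | target

Total step count: 4
Longest linear sequence: 4 steps (1 → 3 → 5 → 6 → 10)

Steps most likely to fail

Step 4. What may go wrong: the enzyme may deliver a sulfuryl group to a flanked C2'/C6' hydroxyl of ring B, place both groups on ring A, or stall at the monosulfate stage while the acceptor slowly oxidises in the weakly alkaline buffer. The fallback replaces biocatalysis by reagent-based sulfation; it sets out from 6 and comes back at 10. Pentaol 6 would be treated with pyridine–sulfur trioxide (about 2.1 equiv) in dry pyridine/DMF at 0 °C under argon. The mixture would be brought to pH 8 with methanolic KOH and the disulfate fraction resolved by preparative ion-pair reversed-phase HPLC, followed by exchange to the potassium form. Chemical sulfation should favour the unhindered hydroxyls, and the symmetry argument given for step 4 identifies the wanted isomer. No new compound is made on the way.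

Step 2. What may go wrong: slow C–O bond formation at the doubly ortho-substituted phenoxide, oxidative consumption of that electron-rich phenoxide by copper, and protodebromination of 4. The fallback swaps the roles of the two rings so that the nucleophile is unhindered and robust; it sets out from 4 and comes back at 5. Bromide 4 would be hydroxylated (KOH, Pd2(dba)3, tBuXPhos, dioxane/water, 100 °C, a zerovalent palladium catalysed aryl halide hydroxylation) to 3,5-dimethoxyphenol F1, which can also be bought. F1 would then be coupled with purchased 2-iodo-1,3,5-trimethoxybenzene F2 under Ullmann conditions (CuI, picolinic acid, K3PO4, DMSO, 100 °C, or classically CuO, K2CO3, pyridine at reflux) to give 5.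

Step 3. What may go wrong: incomplete ether cleavage leaving partly methylated material that is hard to separate, and air oxidation or irreversible adsorption of the very polar pentaol during work-up and chromatography. The fallback traps the crude product as a stable ester and releases it only when needed; it sets out from 5 and comes back at 6. After the BBr3 treatment of 5 and a methanol quench with evaporation, the residue would be acetylated in the same flask (Ac2O, pyridine, DMAP cat.) to 2-[3,5-bis(acetyloxy)phenoxy]benzene-1,3,5-triyl triacetate F3. F3 should be stable on silica and separable from under-demethylated acetates. Acid-catalysed methanolysis (HCl in MeOH, rt, Ar, then evaporation) would then release 6 with only volatile co-products, ready to be dissolved in the degassed buffer of step 4 without chromatography.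

Further compounds
F0 | step 4 | none | none
F1 | step 2 | 3,5-dimethoxyphenol | COc1cc(O)cc(OC)c1
F2 | step 2 | 2-iodo-1,3,5-trimethoxybenzene | COc1cc(OC)c(I)c(OC)c1
F3 | step 3 | 2-[3,5-bis(acetyloxy)phenoxy]benzene-1,3,5-triyl triacetate | CC(=O)Oc1cc(OC(C)=O)cc(Oc2c(OC(C)=O)cc(OC(C)=O)cc2OC(C)=O)c1
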